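**Strategy**

Everything rests on cutting the aryl–ketone bond of the chromanone, between the ketone carbon and ring-B carbon C8 (depsidone numbering). The precursor is the complete depsidone carrying a 3-methylbutanoic acid on O7 through a tertiary ether, with the ring-A phenol masked as its tert-butyl ether. In Eaton's reagent one operation removes that mask and closes the pyranone by intramolecular C–H acylation, delivering mollicellin B. The step exploits ring B: C8 is ortho to O7, para to the diaryl-ether oxygen O5 and next to the C9 methyl, while ring A is deactivated by its formyl and lactone carbonyls. The depsidone itself is assembled by two SNAr reactions, a Teuber oxidation and a carbonylative lactonisation.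

Key step: step 8

Remark on the chemistry: mollicellin B has no stereogenic element (the pyranone C2 carries two methyl groups), so the structure is achiral and no step needs stereocontrol. Compounds 1, 4 and 9 are taken as catalogue chemicals. Depsidone numbering (11H-dibenzo[b,e][1,4]dioxepin-11-one) is used for compounds 8 and 10–12.

**Route**

Step 1
Reactants: 1 2,6-difluoro-4-methylbenzaldehyde
Product: 2 2-(tert-butoxy)-6-fluoro-4-methylbenzaldehyde
Conditions: KOt-Bu (1.05 equiv), THF, −40 → 0 °C
Reagents that add atoms: potassium tert-butoxide CC(C)(C)[O-].[K+]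
Why: Nucleophilic aromatic substitution (SNAr) ortho to the formyl group; the two fluorines are equivalent, so there is no regiochemical question, and the bulky alkoxide plus the donor effect of the first tert-butoxy group should stop the reaction at mono-substitution.

Step 2
Reactants: 2 2-(tert-butoxy)-6-fluoro-4-methylbenzaldehyde
Product: 3 3-bromo-6-(tert-butoxy)-2-fluoro-4-methylbenzaldehyde
Conditions: NBS (1.05 equiv), DMF, 0 °C → rt, dark
Reagents that add atoms: N-bromosuccinimide O=C1CCC(=O)N1Br
Why: Electrophilic aromatic bromination para to the alkoxy group, at the CH flanked by the small fluorine and the methyl group; the only other free position is wedged between the tert-butoxy and methyl groups, and ionic conditions in the dark avoid benzylic bromination.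

Step 3
Reactants: 3 3-bromo-6-(tert-butoxy)-2-fluoro-4-methylbenzaldehyde; 4 orcinol (5-methylbenzene-1,3-diol)
Product: 5 3-bromo-6-(tert-butoxy)-2-(3-hydroxy-5-methylphenoxy)-4-methylbenzaldehyde
Conditions: orcinol (3 equiv), K2CO3 (2 equiv), DMF, 90 °C
Reagents that add atoms: none
Why: SNAr of the fluoride ortho to the formyl group (helped inductively by the adjacent bromine, which is itself meta to the formyl group and so inert) by the phenoxide of symmetric orcinol, used in excess so that mono-arylation should dominate.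

Step 4
Reactants: 5 3-bromo-6-(tert-butoxy)-2-(3-hydroxy-5-methylphenoxy)-4-methylbenzaldehyde
Product: 7 3-bromo-6-(tert-butoxy)-2-(2,5-dihydroxy-3-methylphenoxy)-4-methylbenzaldehyde, via aryloxy-para-quinone 6 (not isolated)
Conditions: (KSO3)2NO (2.5 equiv), KH2PO4 buffer (pH 6), acetone/H2O, 0 °C → rt; then Na2S2O4 (aq), EtOAc, N2, rt
Reagents that add atoms: Fremy's salt (potassium nitrosodisulfonate) [K+].[K+].[O]N(S(=O)(=O)[O-])S(=O)(=O)[O-]
Why: Teuber oxidation converts the only free phenol into the para-quinone at its unsubstituted para carbon (between the aryloxy and methyl groups), and dithionite reduces the quinone in the same flask to the hydroquinone, unveiling the hydroxyl needed for the lactone.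

Step 5
Reactants: 7 3-bromo-6-(tert-butoxy)-2-(2,5-dihydroxy-3-methylphenoxy)-4-methylbenzaldehyde
Product: 8 3-(tert-butoxy)-7-hydroxy-1,9-dimethyl-11-oxo-11H-dibenzo[b,e][1,4]dioxepine-4-carbaldehyde
Conditions: Pd(OAc)2 (5 mol%), Xantphos (7.5 mol%), CO (1 atm), Et3N (3 equiv), toluene (0.01 M), 90 °C
Reagents that add atoms: carbon monoxide [C-]#[O+]
Why: Palladium-catalysed intramolecular aryloxycarbonylation (carbonylative lactonisation): oxidative addition to C–Br, CO insertion and capture of the aroyl-palladium by the hydroquinone hydroxyl ortho to the diaryl ether should close the seven-membered depsidone lactone, the other hydroxyl being out of reach and high dilution suppressing oligomers.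

Step 6
Reactants: 8 3-(tert-butoxy)-7-hydroxy-1,9-dimethyl-11-oxo-11H-dibenzo[b,e][1,4]dioxepine-4-carbaldehyde; 9 3-chloro-3-methylbut-1-yne
Product: 10 3-(tert-butoxy)-1,9-dimethyl-7-[(2-methylbut-3-yn-2-yl)oxy]-11-oxo-11H-dibenzo[b,e][1,4]dioxepine-4-carbaldehyde
Conditions: CuCl2·2H2O (1 mol%), DBU (1.3 equiv), MeCN, 0 °C
Reagents that add atoms: none
Why: Copper-catalysed propargylic etherification of the single free phenol with a tertiary propargylic chloride, the standard entry to aryl 1,1-dimethylpropargyl ethers; aldehyde, lactone and tert-butyl ether should be inert to DBU at 0 °C.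

Step 7
Reactants: 10 3-(tert-butoxy)-1,9-dimethyl-7-[(2-methylbut-3-yn-2-yl)oxy]-11-oxo-11H-dibenzo[b,e][1,4]dioxepine-4-carbaldehyde
Product: 11 3-{[3-(tert-butoxy)-4-formyl-1,9-dimethyl-11-oxo-11H-dibenzo[b,e][1,4]dioxepin-7-yl]oxy}-3-methylbutanoic acid
Conditions: [Rh(cod)Cl]2 (2.5 mol%), P(4-FC6H4)3 (10 mol%), 4-picoline N-oxide (1.5 equiv), H2O (10 equiv), MeCN, 60 °C
Reagents that add atoms: 4-picoline N-oxide Cc1cc[n+]([O-])cc1; water O
Why: Rhodium-catalysed oxygenative (anti-Markovnikov) addition to a terminal alkyne: the Rh-vinylidene is oxidised at its alpha carbon by the N-oxide to a rhodium-bound ketene that water intercepts, giving the acid directly so that no second aldehyde ever sits beside the aryl aldehyde.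

Step 8
Reactants: 11 3-{[3-(tert-butoxy)-4-formyl-1,9-dimethyl-11-oxo-11H-dibenzo[b,e][1,4]dioxepin-7-yl]oxy}-3-methylbutanoic acid
Product: 13 mollicellin B, via free-phenol acid 12 (not isolated)
Conditions: Eaton's reagent (P2O5/MeSO3H 1:10 w/w), 0 °C → 45 °C
Reagents that add atoms: none
Why: Methanesulfonic acid first ionises the tert-butyl aryl ether (loss of 2-methylpropene) to the chelated phenol 12, and P2O5/MeSO3H turns the carboxylic acid into a mixed anhydride/acylium ion that attacks ring-B carbon C8 and rearomatises by proton loss. The closest known reaction type is the intramolecular Friedel–Crafts acylation of 3-aryloxyalkanoic acids to chroman-4-ones in polyphosphoric acid or Eaton's reagent. The pyranone closes as a six-membered ring by electrophilic aromatic substitution, exo with respect to the acylium C–O bond and endo with respect to the C7–C8 arene bond; no stereocentre is formed. The step needs site selectivity between the two carbons the tether can reach, C8 and C6: C8 is para to the donor O5 and ortho to the C9 methyl, the pattern at which 3-(3-alkoxyphenoxy)alkanoic acids and orcinol ethers are acylated, whereas C6 lies in the bay between O5 and O7 facing the C4 formyl group. Ring A cannot compete because it is out of reach of the tether and deactivated by two carbonyl groups, the lactone has no free ortho or para position for a Fries shift, and the moderate temperature is chosen to keep ionisation of the tertiary aryl ether slower than acylation.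

**Compound list**

1 | 2,6-difluoro-4-methylbenzaldehyde | Cc1cc(F)c(C=O)c(F)c1 | starting material
2 | 2-(tert-butoxy)-6-fluoro-4-methylbenzaldehyde | Cc1cc(F)c(C=O)c(OC(C)(C)C)c1 | intermediate
3 | 3-bromo-6-(tert-butoxy)-2-fluoro-4-methylbenzaldehyde | Cc1cc(OC(C)(C)C)c(C=O)c(F)c1Br | intermediate
4 | orcinol (5-methylbenzene-1,3-diol) | Cc1cc(O)cc(O)c1 | starting material
5 | 3-bromo-6-(tert-butoxy)-2-(3-hydroxy-5-methylphenoxy)-4-methylbenzaldehyde | Cc1cc(O)cc(Oc2c(Br)c(C)cc(OC(C)(C)C)c2C=O)c1 | intermediate
6 | 3-bromo-6-(tert-butoxy)-4-methyl-2-[(5-methyl-3,6-dioxocyclohexa-1,4-dien-1-yl)oxy]benzaldehyde (aryloxy-para-quinone, not isolated) | CC1=CC(=O)C=C(Oc2c(Br)c(C)cc(OC(C)(C)C)c2C=O)C1=O | intermediate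
7 | 3-bromo-6-(tert-butoxy)-2-(2,5-dihydroxy-3-methylphenoxy)-4-methylbenzaldehyde | Cc1cc(O)cc(Oc2c(Br)c(C)cc(OC(C)(C)C)c2C=O)c1O | intermediate
8 | 3-(tert-butoxy)-7-hydroxy-1,9-dimethyl-11-oxo-11H-dibenzo[b,e][1,4]dioxepine-4-carbaldehyde | Cc1cc(OC(C)(C)C)c(C=O)c2c1C(=O)Oc1c(C)cc(O)cc1O2 | intermediate
9 | 3-chloro-3-methylbut-1-yne | CC(C)(Cl)C#C | starting material
10 | 3-(tert-butoxy)-1,9-dimethyl-7-[(2-methylbut-3-yn-2-yl)oxy]-11-oxo-11H-dibenzo[b,e][1,4]dioxepine-4-carbaldehyde | Cc1cc(OC(C)(C)C)c(C=O)c2c1C(=O)Oc1c(C)cc(OC(C)(C)C#C)cc1O2 | intermediate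
11 | 3-{[3-(tert-butoxy)-4-formyl-1,9-dimethyl-11-oxo-11H-dibenzo[b,e][1,4]dioxepin-7-yl]oxy}-3-methylbutanoic acid | Cc1cc(OC(C)(C)C)c(C=O)c2c1C(=O)Oc1c(C)cc(OC(C)(C)CC(=O)O)cc1O2 | intermediate
12 | 3-[(4-formyl-3-hydroxy-1,9-dimethyl-11-oxo-11H-dibenzo[b,e][1,4]dioxepin-7-yl)oxy]-3-methylbutanoic acid (free-phenol acid, not isolated) | Cc1cc(O)c(C=O)c2c1C(=O)Oc1c(C)cc(OC(C)(C)CC(=O)O)cc1O2 | intermediate
13 | mollicellin B | Cc1cc(O)c(C=O)c2c1C(=O)Oc1c(cc3c(c1C)C(=O)CC(C)(C)O3)O2 | target

**Count**

Total steps: 8. Longest linear sequence: 8 steps (from 1; compounds 4 and 9 enter as purchased reagents).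

**Steps most likely to fail, with fallbacks**

Step 8 (key step). The acylium ion may close onto C6 instead of C8, since both carbons are ortho to O7 and the electronic preference for C8 is modest. The fallback turns that same bias into a blocking group. It sets out from 8: NBS (1 equiv, MeCN, 0 °C) should brominate the phenol at the more nucleophilic ortho carbon, giving 6-bromo-3-(tert-butoxy)-7-hydroxy-1,9-dimethyl-11-oxo-11H-dibenzo[b,e][1,4]dioxepine-4-carbaldehyde F1. Propargylation with 9 as in step 6 gives the bromo propargyl ether F2, and oxygenative hydration as in step 7 gives the bromo acid F3. In Eaton's reagent F3 should lose the tert-butyl group to the bromo free-phenol acid F4 (not isolated) and can then acylate only C8, giving 6-bromomollicellin B F5. Palladium-catalysed transfer hydrodebromination (Pd(OAc)2, PPh3, HCO2Na, DMF, 80 °C), which should spare the aldehyde and ketone, comes back to the route at 13.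

Step 5. Oxidative addition into the doubly ortho-substituted, electron-rich C–Br bond may be slow, leaving time for the air-sensitive hydroquinone to be oxidised, to be acylated intermolecularly at its unhindered hydroxyl, or to undergo non-carbonylative C–O reductive elimination. The fallback separates carbon insertion from ring closure and sets out from 5, where ring B is still a robust mono-phenol. Hydroxycarbonylation (Pd(OAc)2, Xantphos, CO 1 atm, K2CO3, dioxane/H2O, 90 °C) gives 4-(tert-butoxy)-3-formyl-2-(3-hydroxy-5-methylphenoxy)-6-methylbenzoic acid F6. Teuber oxidation as in step 4 gives the quinone acid F7 (not isolated), and dithionite gives 4-(tert-butoxy)-2-(2,5-dihydroxy-3-methylphenoxy)-3-formyl-6-methylbenzoic acid F8. Carbodiimide lactonisation (DCC, CH2Cl2/THF, high dilution, rt), the classical depsidone closure, comes back to the route at 8.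

Step 7. The aryloxide may be expelled from the metal vinylidene (propargylic ionisation), or rhodium may engage the aryl aldehyde, so that the alkyne is consumed without clean oxygen transfer. The fallback reaches the acid in two redox-neutral/oxidative stages and sets out from 10. Ruthenium-catalysed anti-Markovnikov hydration (CpRu(MeCN)3PF6, 5,5'-bis(trifluoromethyl)-2,2'-bipyridine, NMP/H2O, rt) gives 3-(tert-butoxy)-1,9-dimethyl-7-[(2-methyl-4-oxobutan-2-yl)oxy]-11-oxo-11H-dibenzo[b,e][1,4]dioxepine-4-carbaldehyde F9. Pinnick oxidation with limiting chlorite (NaClO2 1.1 equiv, NaH2PO4, 2-methyl-2-butene, t-BuOH/H2O, 0 °C) should oxidise the aliphatic aldehyde ahead of the doubly ortho-substituted aryl aldehyde and comes back to the route at 11.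

**Further compounds**

F1 | step 8 | 6-bromo-3-(tert-butoxy)-7-hydroxy-1,9-dimethyl-11-oxo-11H-dibenzo[b,e][1,4]dioxepine-4-carbaldehyde | Cc1cc(OC(C)(C)C)c(C=O)c2c1C(=O)Oc1c(C)cc(O)c(Br)c1O2
F2 | step 8 | 6-bromo-3-(tert-butoxy)-1,9-dimethyl-7-[(2-methylbut-3-yn-2-yl)oxy]-11-oxo-11H-dibenzo[b,e][1,4]dioxepine-4-carbaldehyde | Cc1cc(OC(C)(C)C)c(C=O)c2c1C(=O)Oc1c(C)cc(OC(C)(C)C#C)c(Br)c1O2
F3 | step 8 | 3-{[6-bromo-3-(tert-butoxy)-4-formyl-1,9-dimethyl-11-oxo-11H-dibenzo[b,e][1,4]dioxepin-7-yl]oxy}-3-methylbutanoic acid | Cc1cc(OC(C)(C)C)c(C=O)c2c1C(=O)Oc1c(C)cc(OC(C)(C)CC(=O)O)c(Br)c1O2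
F4 | step 8 | 3-[(6-bromo-4-formyl-3-hydroxy-1,9-dimethyl-11-oxo-11H-dibenzo[b,e][1,4]dioxepin-7-yl)oxy]-3-methylbutanoic acid | Cc1cc(O)c(C=O)c2c1C(=O)Oc1c(C)cc(OC(C)(C)CC(=O)O)c(Br)c1O2
F5 | step 8 | 6-bromomollicellin B (bromine on the ring-B carbon between the two ether oxygens) | Cc1cc(O)c(C=O)c2c1C(=O)Oc1c(c(Br)c3c(c1C)C(=O)CC(C)(C)O3)O2
F6 | step 5 | 4-(tert-butoxy)-3-formyl-2-(3-hydroxy-5-methylphenoxy)-6-methylbenzoic acid | Cc1cc(O)cc(Oc2c(C(=O)O)c(C)cc(OC(C)(C)C)c2C=O)c1
F7 | step 5 | 4-(tert-butoxy)-3-formyl-6-methyl-2-[(5-methyl-3,6-dioxocyclohexa-1,4-dien-1-yl)oxy]benzoic acid | CC1=CC(=O)C=C(Oc2c(C(=O)O)c(C)cc(OC(C)(C)C)c2C=O)C1=O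
F8 | step 5 | 4-(tert-butoxy)-2-(2,5-dihydroxy-3-methylphenoxy)-3-formyl-6-methylbenzoic acid | Cc1cc(O)cc(Oc2c(C(=O)O)c(C)cc(OC(C)(C)C)c2C=O)c1O
F9 | step 7 | 3-(tert-butoxy)-1,9-dimethyl-7-[(2-methyl-4-oxobutan-2-yl)oxy]-11-oxo-11H-dibenzo[b,e][1,4]dioxepine-4-carbaldehyde | Cc1cc(OC(C)(C)C)c(C=O)c2c1C(=O)Oc1c(C)cc(OC(C)(C)CC=O)cc1O2
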